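## Retrosynthetic overview

- **Labels:** quinolone A carries ring C (O4–C(c)H–C(b)H–C(a)H–C3, isobutenyl on C(a)). Quinolone B carries ring D (O4–CMe2–C(b)H–C(c)H–C3). Rings C and D share the C(b)–C(c) bond.
- **Enabling feature:** the ten carbons between the two quinolone C3 atoms form one lavandulyl chain, C(c)–C(b)(CMe2)–C(a)–CH=CMe2, flanked by two copies of the same C3/O4 bis-nucleophile. Ring D holds the atom sequence O4–C4=C3–C(c)–C(b)–CMe2 of a 1-oxatriene closed at O–CMe2.
- **Key disconnections (one operation):** O4(A)–C(c) (hydroalkoxylation, ring C), O4(B)–CMe2 (oxa-6π, ring D), C3(B)=C(c) (Knoevenagel) and C3(A)–C(a) (catalytic asymmetric Michael addition). These lead back to two 4-hydroxyquinolones plus 2-isopropenyl-5-methylhexa-2,4-dienal.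
- **Building blocks:** the dienal comes from ethyl 3-methylbut-2-enoate and 3-methylbut-2-enal (α-aldol, elimination, reduction, oxidation). The quinolone comes from 2,3-dimethoxyaniline (N-methylation, malonylation, Friedel–Crafts ring closure).
- **Ring order:** pyridone ring of the quinolone, then ring D, then ring C.

Key step: step 8

Assumption: the sense of induction of the 9-amino(9-deoxy)epi-cinchona catalyst on the dienal is not assigned in advance. The pseudo-enantiomer that delivers the quinolone to the Si face of C3 is used.

## Route

Step 1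
Reactants: 1 2,3-dimethoxyaniline
Product: 3 2,3-dimethoxy-N-methylaniline, via N-methoxymethyl aniline 2 (not isolated)
Conditions: (CH2O)n, NaOMe, MeOH, reflux; then NaBH4, reflux
Reagents that add atoms: paraformaldehyde (as formaldehyde), C=O
Why: Reductive amination in which the formaldehyde adduct 2 is formed completely before hydride is added, so the reaction should stop at one N-methyl group; no stereocenter is formed.

Step 2
Reactants: 3 2,3-dimethoxy-N-methylaniline; 4 Meldrum's acid (2,2-dimethyl-1,3-dioxane-4,6-dione)
Product: 5 3-[(2,3-dimethoxyphenyl)(methyl)amino]-3-oxopropanoic acid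
Conditions: toluene, 110 °C
Reagents that add atoms: none
Why: Aminolysis of Meldrum's acid (N-acylation with loss of acetone) should give the malonic acid monoanilide directly without a coupling reagent; no stereocenter is formed.

Step 3
Reactants: 5 3-[(2,3-dimethoxyphenyl)(methyl)amino]-3-oxopropanoic acid
Product: 6 4-hydroxy-7,8-dimethoxy-1-methylquinolin-2(1H)-one
Conditions: Eaton's reagent (P2O5 in MeSO3H), 70 °C
Reagents that add atoms: none
Why: Intramolecular Friedel–Crafts acylation can occur only at the single free position ortho to nitrogen, which is also para to a methoxy group, and enolisation then gives the 4-hydroxy-2-quinolone.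

Step 4
Reactants: 7 ethyl 3-methylbut-2-enoate; 8 3-methylbut-2-enal
Product: 9 ethyl 3-hydroxy-5-methyl-2-(prop-1-en-2-yl)hex-4-enoate (racemic mixture of diastereomers)
Conditions: LiN(i-Pr)2, THF, −78 °C; then 8, −78 °C; AcOH quench at −78 °C
Reagents that add atoms: none
Why: Deconjugative aldol addition, in which the lithium dienolate from γ-deprotonation reacts under kinetic control at its α-carbon and 1,2 at the enal; the two new stereocenters need no control because step 5 erases both.

Step 5
Reactants: 9 ethyl 3-hydroxy-5-methyl-2-(prop-1-en-2-yl)hex-4-enoate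
Product: 11 ethyl (2E)-5-methyl-2-(prop-1-en-2-yl)hexa-2,4-dienoate, via acetate 10 (not isolated)
Conditions: Ac2O, Et3N, DMAP (cat.), CH2Cl2, 0 °C to rt; then DBU, rt
Reagents that add atoms: none
Why: E1cB elimination of the β-acetoxy ester through its doubly activated α-proton should give the cross-conjugated triene ester, with the isobutenyl group trans to the ester group for steric reasons.

Step 6
Reactants: 11 ethyl (2E)-5-methyl-2-(prop-1-en-2-yl)hexa-2,4-dienoate
Product: 12 (2E)-5-methyl-2-(prop-1-en-2-yl)hexa-2,4-dien-1-ol
Conditions: i-Bu2AlH (2.2 equiv), CH2Cl2, −78 °C; then aq. potassium sodium tartrate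
Reagents that add atoms: none
Why: 1,2-Reduction of a conjugated ester with i-Bu2AlH stops at the allylic alcohol and leaves the three C=C bonds and their geometry untouched.

Step 7
Reactants: 12 (2E)-5-methyl-2-(prop-1-en-2-yl)hexa-2,4-dien-1-ol
Product: 13 (2E)-5-methyl-2-(prop-1-en-2-yl)hexa-2,4-dienal
Conditions: activated MnO2, CH2Cl2, rt; used at once
Reagents that add atoms: none
Why: Oxidation of an allylic alcohol with MnO2 is neutral and mild, so the alkene geometry and the sensitive triene should survive.

Step 8
Reactants: 13 (2E)-5-methyl-2-(prop-1-en-2-yl)hexa-2,4-dienal; 6 4-hydroxy-7,8-dimethoxy-1-methylquinolin-2(1H)-one (two equivalents)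
Product: 17 CNP0314650.1 (target), via Michael adduct enal 14 (not isolated), via 1-oxatriene 15 (not isolated), via 2H-pyran 16 (not isolated)
Conditions: 6 (2.1 equiv), 9-amino(9-deoxy)epi-quinine or 9-amino(9-deoxy)epi-quinidine (20 mol %, of the pseudo-enantiomeric series that gives (3S)-14), CF3CO2H (40 mol %), CH2Cl2, 0 °C to rt; then camphorsulfonic acid (30 mol %), 40 °C
Reagents that add atoms: none
Why: Proposed new method: the primary amine salt turns 13 into an iminium ion that is open to attack only at C3 (= C(a), β-monosubstituted; the δ-carbon is blocked by two methyl groups), so the first 6 adds through its C3 in a Michael reaction, and the dienamine so formed, which contains the isopropenyl group, is reprotonated at its terminal CH2 to the β,β-dimethyl iminium ion of 14, which accepts the second 6 only in 1,2-fashion and loses the amine (Knoevenagel condensation) to give 1-oxatriene 15. Ring D then closes by disrotatory oxa-6π electrocyclisation of 15, in which O4 of quinolone B bonds to CMe2 (16), and ring C closes by acid-catalysed hydroalkoxylation of 16, that is protonation of the C(b)=C(c) bond at C(b) and 6-exo-trig capture of the vinylogous oxocarbenium ion at C(c) by the 4-OH of quinolone A. The closest known reaction types are the iminium-catalysed Michael addition of 4-hydroxycoumarins and 4-hydroxy-2-quinolones to enals and enones, the activation of α-branched enals by 9-amino(9-deoxy)epi-cinchona salts, and the Knoevenagel/oxa-6π annulation of 4-hydroxy-2-quinolones with 3-methylbut-2-enal; what is new is their relay on one cross-conjugated dienal. C(a) is set by the catalyst, whose protonated quinuclidine should guide the quinolonate to the Si face of C3 of the E-iminium ion. C(b) and C(c) are set by C(a) under thermodynamic control, because protonation at C(b) and C(c)–O bond formation are reversible and only the cis-fused isomer with isobutenyl anti to CMe2 places both the isobutenyl group (in ring C) and the C(c)–O bond (in ring D) pseudo-axial, away from the neighbouring lactam carbonyl groups (A1,3 strain). The step needs 1,4- before 1,2-attack (secured by the change in β-substitution of the iminium ion), closure through O4 and not O2 (secured by the more stable 2-quinolone form) and protonation of C(b)=C(c) in preference to the isobutenyl group (secured by the 4-oxygen donor of quinolone B, which is conjugated only with the former).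

## Compound list

1 | 2,3-dimethoxyaniline | COc1cccc(N)c1OC | starting material
2 | N-(methoxymethyl)-2,3-dimethoxyaniline | COCNc1cccc(OC)c1OC | intermediate
3 | 2,3-dimethoxy-N-methylaniline | CNc1cccc(OC)c1OC | intermediate
4 | Meldrum's acid (2,2-dimethyl-1,3-dioxane-4,6-dione) | CC1(C)OC(=O)CC(=O)O1 | starting material
5 | 3-[(2,3-dimethoxyphenyl)(methyl)amino]-3-oxopropanoic acid | COc1cccc(N(C)C(=O)CC(=O)O)c1OC | intermediate
6 | 4-hydroxy-7,8-dimethoxy-1-methylquinolin-2(1H)-one | COc1ccc2c(O)cc(=O)n(C)c2c1OC | intermediate
7 | ethyl 3-methylbut-2-enoate | CCOC(=O)C=C(C)C | starting material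
8 | 3-methylbut-2-enal | CC(C)=CC=O | starting material
9 | ethyl 3-hydroxy-5-methyl-2-(prop-1-en-2-yl)hex-4-enoate (racemic, both diastereomers) | CCOC(=O)C(C(C)=C)C(O)C=C(C)C | intermediate
10 | ethyl 3-acetoxy-5-methyl-2-(prop-1-en-2-yl)hex-4-enoate (racemic, both diastereomers) | CCOC(=O)C(C(C)=C)C(OC(C)=O)C=C(C)C | intermediate
11 | ethyl (2E)-5-methyl-2-(prop-1-en-2-yl)hexa-2,4-dienoate | CCOC(=O)/C(=C/C=C(C)C)C(C)=C | intermediate
12 | (2E)-5-methyl-2-(prop-1-en-2-yl)hexa-2,4-dien-1-ol | OC/C(=C/C=C(C)C)C(C)=C | intermediate
13 | (2E)-5-methyl-2-(prop-1-en-2-yl)hexa-2,4-dienal | O=C/C(=C/C=C(C)C)C(C)=C | intermediate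
14 | (3S)-3-(4-hydroxy-7,8-dimethoxy-1-methyl-2-oxo-1,2-dihydroquinolin-3-yl)-5-methyl-2-(propan-2-ylidene)hex-4-enal | COc1ccc2c(O)c(c(=O)n(C)c2c1OC)[C@@H](C=C(C)C)C(C=O)=C(C)C | intermediate
15 | (3E)-3-[(3S)-3-(4-hydroxy-7,8-dimethoxy-1-methyl-2-oxo-1,2-dihydroquinolin-3-yl)-5-methyl-2-(propan-2-ylidene)hex-4-enylidene]-7,8-dimethoxy-1-methylquinoline-2,4(1H,3H)-dione | COc1ccc2c(O)c(c(=O)n(C)c2c1OC)[C@@H](C=C(C)C)C(=C(C)C)/C=C1\C(=O)c2ccc(OC)c(OC)c2N(C)C1=O | intermediate
16 | 3-[(1S)-1-(4-hydroxy-7,8-dimethoxy-1-methyl-2-oxo-1,2-dihydroquinolin-3-yl)-3-methylbut-2-enyl]-7,8-dimethoxy-2,2,6-trimethyl-2H-pyrano[3,2-c]quinolin-5(6H)-one | COc1ccc2c(O)c(c(=O)n(C)c2c1OC)[C@@H](C=C(C)C)C1=Cc2c(c3ccc(OC)c(OC)c3n(C)c2=O)OC1(C)C | intermediate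
17 | CNP0314650.1: cis-fused bis(pyrano[3,2-c]quinolin-5-one) dimer, C(a) S, C(b) S, C(c) R; H on C(b) and H on C(c) cis, isobutenyl on C(a) trans to CMe2 on C(b) | COc1ccc2c3c(c(=O)n(C)c2c1OC)[C@@H](C=C(C)C)[C@H]1[C@@H](O3)c2c(c3ccc(OC)c(OC)c3n(C)c2=O)OC1(C)C | target

## Step count and risks

Total steps: 8. Longest linear sequence: 5 steps (7 → 9 → 11 → 12 → 13 → 17). The quinolone branch (1 → 3 → 5 → 6) joins at step 8.

**Step 8.**
- What may go wrong:
  - poor facial selectivity in the first addition to the α-branched iminium ion;
  - premature 1,2-attack of the quinolone on the dienal;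
  - acid-induced shift of the 4-OH of quinolone A onto the isobutenyl group during the last stage.
- Fallback (known chemistry), setting out from 6 and 8:
  - Knoevenagel condensation and oxa-6π electrocyclisation under ethylenediammonium diacetate (MeOH, reflux) gives veprisine F1.
  - F1 is heated in 1,2-dichlorobenzene at about 200 °C. Part of it opens to the oxadiene, which adds to the pyran C=C bond of a second molecule. This is the inverse-electron-demand hetero-Diels–Alder dimerisation known for 2,2-dimethylpyranoquinolinones.
  - After chromatographic removal of isomeric dimers, this gives racemic material, that is 17 together with the mirror image of 17 F2.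
  - The enantiomers are separated by preparative HPLC on a chiral stationary phase, and the route is rejoined at 17.

**Step 5.**
- What may go wrong: erosion of the alkene geometry, or loss of the cross-conjugated triene by 6π-electrocyclisation or polymerisation during acetylation and elimination.
- Fallback, setting out from 8:
  - Condensation with tert-butylamine over MgSO4 gives (E)-N-tert-butyl-3-methylbut-2-en-1-imine F3.
  - γ-Deprotonation with LiN(i-Pr)2 (THF, −78 °C) and reaction at the α-carbon with a second portion of 8 gives the hydroxy imine F4.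
  - Aqueous oxalic acid hydrolyses the imine and dehydrates the aldol (directed aldol condensation of a metallated aldimine). The route is rejoined at 13, and 9 to 12 are bypassed.

**Step 3.**
- What may go wrong: decarboxylation of the malonamic acid before ring closure, or loss of the methyl group of the methoxy group next to nitrogen in the strong acid.
- Fallback, setting out from 3: thermal cyclocondensation with bis(2,4,6-trichlorophenyl) malonate in diphenyl ether at about 200 °C acylates nitrogen and then the free ortho carbon without any acid. The route is rejoined at 6, and 5 is bypassed. This fallback makes no new compound (F0).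

## Further compounds

F1 | step 8 | veprisine (7,8-dimethoxy-2,2,6-trimethyl-2H-pyrano[3,2-c]quinolin-5(6H)-one) | COc1ccc2c3c(c(=O)n(C)c2c1OC)C=CC(C)(C)O3
F2 | step 8 | mirror image of 17 | COc1ccc2c3c(c(=O)n(C)c2c1OC)[C@H](C=C(C)C)[C@@H]1[C@H](O3)c2c(c3ccc(OC)c(OC)c3n(C)c2=O)OC1(C)C
F3 | step 5 | (E)-N-tert-butyl-3-methylbut-2-en-1-imine | CC(C)=C/C=N/C(C)(C)C
F4 | step 5 | (E)-1-(tert-butylimino)-5-methyl-2-(prop-1-en-2-yl)hex-4-en-3-ol (racemic, both diastereomers) | CC(C)=CC(O)C(C(C)=C)/C=N/C(C)(C)C
F0 | step 3 | none | none
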